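**Plan**

- Retrosynthesis: the three benzyl ethers are removed last. Ring C is cut at O1–C8a, leaving an open 1,3-diketone with hydrogen on the future C8a. The diketone is cut at C2–C3 into a ring A methyl ketone and a ring B ester. The ketone goes back through C3–C4 (methyl addition to an aldehyde) and the C5–O bond (hydroxylation of a bromide) to syringaldehyde.
- Enabling feature: in scaposin C8a carries O1 and sits ortho to the C8 methoxyl and para to the C6 methoxyl. A ring A in which this carbon still bears hydrogen is syringaldehyde with one extra oxygen at C5, and this C–H carbon is where a ring A radical cation should accept an oxygen nucleophile.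
- Forward: ring A is completed from syringaldehyde and ring B comes from 3-hydroxy-4,5-dimethoxybenzoic acid. A Claisen condensation joins them, ring C is closed last by anodic C–H/O–H coupling, and hydrogenolysis frees the three phenols.
- Stereochemistry: the target is achiral. The only stereocenter on the way, a benzylic carbinol, is racemic and is erased by oxidation.

Key step: step 8

Assumption: the 1,3-diketone is written as its diketo tautomer, although it should be present mainly as the enol, which is the form that cyclizes.

**Route**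

Step 1
Reactants: 1 syringaldehyde (4-hydroxy-3,5-dimethoxybenzaldehyde)
Product: 2 2-bromo-4-hydroxy-3,5-dimethoxybenzaldehyde
Conditions: Br2 (1.0 equiv), AcOH, rt
Reagents that add atoms: bromine, BrBr
Why: Electrophilic aromatic bromination; both positions ortho to the phenol are blocked, so bromine should enter one of the two equivalent carbons ortho to one methoxyl and para to the other, and one equivalent in dry acetic acid should stop at the monobromide and disfavor ipso attack at the formyl-bearing carbon.

Step 2
Reactants: 2 2-bromo-4-hydroxy-3,5-dimethoxybenzaldehyde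
Product: 3 2,4-dihydroxy-3,5-dimethoxybenzaldehyde
Conditions: NaOH, CuI (cat.), 1,10-phenanthroline (cat.), H2O/DMSO, 110 °C, N2; then aq. HCl
Reagents that add atoms: sodium hydroxide, [Na+].[OH-]
Why: Copper-catalyzed Ullmann-type hydroxylation of an aryl bromide; the ortho formyl group should assist the copper insertion, and the para phenoxide makes the aldehyde a vinylogous carboxylate that resists Cannizzaro disproportionation, as in the classical conversion of bromovanillins into hydroxyvanillins.

Step 3
Reactants: 3 2,4-dihydroxy-3,5-dimethoxybenzaldehyde; 4 benzyl bromide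
Product: 5 2,4-bis(benzyloxy)-3,5-dimethoxybenzaldehyde
Conditions: BnBr (2.4 equiv), K2CO3, DMF, 60 °C
Reagents that add atoms: benzyl bromide, BrCc1ccccc1
Why: Williamson etherification; both phenoxides should be O-benzylated, the chelated 2-OH needing the excess reagent and warming, while the aldehyde is untouched.

Step 4
Reactants: 5 2,4-bis(benzyloxy)-3,5-dimethoxybenzaldehyde
Product: 6 1-[2,4-bis(benzyloxy)-3,5-dimethoxyphenyl]ethanol (racemic)
Conditions: MeMgBr, THF, 0 °C; then aq. NH4Cl
Reagents that add atoms: methylmagnesium bromide, C[Mg]Br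
Why: Grignard addition to the aldehyde brings in the carbon that becomes C3; the carbinol center forms without control, which does not matter because the next step oxidizes it.

Step 5
Reactants: 6 1-[2,4-bis(benzyloxy)-3,5-dimethoxyphenyl]ethanol
Product: 7 1-[2,4-bis(benzyloxy)-3,5-dimethoxyphenyl]ethanone
Conditions: Dess–Martin periodinane, CH2Cl2, rt
Reagents that add atoms: none
Why: Dess–Martin oxidation of a benzylic secondary alcohol to the aryl methyl ketone under neutral conditions that leave the benzyl and methyl ethers alone.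

Step 6
Reactants: 8 3-hydroxy-4,5-dimethoxybenzoic acid; 4 benzyl bromide
Product: 9 benzyl 3-(benzyloxy)-4,5-dimethoxybenzoate
Conditions: BnBr (2.3 equiv), K2CO3, DMF, 60 °C
Reagents that add atoms: benzyl bromide, BrCc1ccccc1
Why: Williamson-type O-alkylation of the carboxylate and the phenoxide in one operation; the benzyl ester serves directly as the acyl donor in step 7.

Step 7
Reactants: 7 1-[2,4-bis(benzyloxy)-3,5-dimethoxyphenyl]ethanone; 9 benzyl 3-(benzyloxy)-4,5-dimethoxybenzoate
Product: 11 1-[2,4-bis(benzyloxy)-3,5-dimethoxyphenyl]-3-[3-(benzyloxy)-4,5-dimethoxyphenyl]propane-1,3-dione, via lithium enolate of the ring A ketone 10 (not isolated)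
Conditions: LiN(SiMe3)2 (2.5 equiv), THF, −78 °C; then 9, −78 °C → 50 °C; aq. HCl
Reagents that add atoms: none
Why: Crossed Claisen condensation forming C2–C3; the ketone is fully enolized before the non-enolizable ester is added, so only one coupling direction is possible, and deprotonation of the diketone by the excess base drives the acylation forward.

Step 8
Reactants: 11 1-[2,4-bis(benzyloxy)-3,5-dimethoxyphenyl]-3-[3-(benzyloxy)-4,5-dimethoxyphenyl]propane-1,3-dione
Product: 12 5,7,5'-tri-O-benzylscaposin (5,7-bis(benzyloxy)-2-[3-(benzyloxy)-4,5-dimethoxyphenyl]-6,8-dimethoxy-4H-chromen-4-one)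
Conditions: graphite anode, Pt cathode, undivided cell, constant current (ca. 2.2 F/mol), Bu4NPF6, (CF3)2CHOH, rt
Reagents that add atoms: none
Why: Proposed new method: ring A, with four oxygen donors, should be the first part of 11 to give up an electron at the anode, and in its radical cation the carbon that becomes C8a (ortho to one methoxyl, para to the other, and the only ring A carbon bearing hydrogen) should be attacked by the oxygen of the enolized C2 carbonyl, after which a second electron transfer and proton loss restore the arene while hydrogen is evolved at the cathode. The closest known reaction type is the anodic dehydrogenative C–O cyclization of electron-rich arenes in (CF3)2CHOH, as in the lactonization of biaryl-2-carboxylic acids. Ring C closes as a six-membered ring by oxygen attack on the arene carbon ortho to the acyl group, so the new ring shares the C4a–C8a bond with ring A (formally 6-endo with respect to that bond). No stereocenter is formed. The step needs attack at C8a and not at the benzyloxy-bearing C5, and oxidation of ring A before ring B, the benzyl groups or the product: only the adduct at C8a can rearomatize by proton loss whereas ipso attack at C5 is reversible, ring A has one more donor than ring B, and the flavone, with ring A conjugated to the pyranone carbonyl, should be harder to oxidize than 11.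

Step 9
Reactants: 12 5,7,5'-tri-O-benzylscaposin
Product: 13 scaposin (5,7-dihydroxy-2-(3-hydroxy-4,5-dimethoxyphenyl)-6,8-dimethoxy-4H-chromen-4-one)
Conditions: H2 (1 atm), 10% Pd/C, EtOAc/MeOH, rt
Reagents that add atoms: none
Why: Catalytic hydrogenolysis of the three aryl benzyl ethers; the pyranone double bond of a flavone and the methyl ethers should not be reduced at one atmosphere and room temperature.

**Compound list**

1 | syringaldehyde (4-hydroxy-3,5-dimethoxybenzaldehyde) | COc1cc(C=O)cc(OC)c1O | starting material
2 | 2-bromo-4-hydroxy-3,5-dimethoxybenzaldehyde | O=Cc1cc(OC)c(O)c(OC)c1Br | intermediate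
3 | 2,4-dihydroxy-3,5-dimethoxybenzaldehyde | O=Cc1cc(OC)c(O)c(OC)c1O | intermediate
4 | benzyl bromide | BrCc1ccccc1 | starting material
5 | 2,4-bis(benzyloxy)-3,5-dimethoxybenzaldehyde | O=Cc1cc(OC)c(OCc2ccccc2)c(OC)c1OCc1ccccc1 | intermediate
6 | 1-[2,4-bis(benzyloxy)-3,5-dimethoxyphenyl]ethanol (racemic) | CC(O)c1cc(OC)c(OCc2ccccc2)c(OC)c1OCc1ccccc1 | intermediate
7 | 1-[2,4-bis(benzyloxy)-3,5-dimethoxyphenyl]ethanone | CC(=O)c1cc(OC)c(OCc2ccccc2)c(OC)c1OCc1ccccc1 | intermediate
8 | 3-hydroxy-4,5-dimethoxybenzoic acid | COc1cc(C(=O)O)cc(O)c1OC | starting material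
9 | benzyl 3-(benzyloxy)-4,5-dimethoxybenzoate | COc1cc(C(=O)OCc2ccccc2)cc(OCc2ccccc2)c1OC | intermediate
10 | lithium enolate of ketone 7 (lithium 1-[2,4-bis(benzyloxy)-3,5-dimethoxyphenyl]ethenolate) | [Li+].[O-]C(=C)c1cc(OC)c(OCc2ccccc2)c(OC)c1OCc1ccccc1 | intermediate
11 | 1-[2,4-bis(benzyloxy)-3,5-dimethoxyphenyl]-3-[3-(benzyloxy)-4,5-dimethoxyphenyl]propane-1,3-dione | O=C(CC(=O)c1cc(OC)c(OC)c(OCc2ccccc2)c1)c1cc(OC)c(OCc2ccccc2)c(OC)c1OCc1ccccc1 | intermediate
12 | 5,7,5'-tri-O-benzylscaposin | COc1cc(-c2cc(=O)c3c(OCc4ccccc4)c(OC)c(OCc5ccccc5)c(OC)c3o2)cc(OCc6ccccc6)c1OC | intermediate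
13 | scaposin | COc1cc(-c2cc(=O)c3c(O)c(OC)c(O)c(OC)c3o2)cc(O)c1OC | target

**Count**

Total steps: 9. Longest linear sequence: 8 steps (steps 1–5, 7, 8, 9).

**Steps most likely to fail**

1. Step 8. The electrolysis may take other courses: oxidative coupling at the C3 methylene, oxidation of ring B, loss of a benzyl group from the ring A radical cation, or further oxidation of the flavone. Fallback, from 7 back to 12: ring bromination of 7 with N-bromosuccinimide in MeCN at the one free ring position should give 1-[2,4-bis(benzyloxy)-6-bromo-3,5-dimethoxyphenyl]ethanone F1. Claisen condensation of F1 with 9 under the conditions of step 7 should give 1-[2,4-bis(benzyloxy)-6-bromo-3,5-dimethoxyphenyl]-3-[3-(benzyloxy)-4,5-dimethoxyphenyl]propane-1,3-dione F2. Intramolecular Ullmann-type O-arylation of its enolate (CuI, K2CO3, DMF, 100 °C), a known route from 1-(2-bromoaryl)-1,3-diketones to flavones, then closes the same O1–C8a bond and gives 12.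

2. Step 2. Hot alkali may cause hydrodebromination, disproportionation of the aldehyde or air oxidation of the electron-rich dihydroxy aldehyde. Fallback, from 2 back to 5: benzylation of 2 (BnBr, K2CO3, DMF) should give 4-(benzyloxy)-2-bromo-3,5-dimethoxybenzaldehyde F3. Miyaura borylation (B2pin2, PdCl2(dppf), KOAc, dioxane, 90 °C) should give 4-(benzyloxy)-3,5-dimethoxy-2-(4,4,5,5-tetramethyl-1,3,2-dioxaborolan-2-yl)benzaldehyde F4. Oxidation of the C–B bond (NaBO3·4H2O, THF/H2O, rt) should give 4-(benzyloxy)-2-hydroxy-3,5-dimethoxybenzaldehyde F5, and a second benzylation gives 5.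

3. Step 7. Acylation of the hindered enolate by the electron-rich ester may stall, with proton transfer returning the ketone. Fallback, from 7 back to 11: purchased 3-hydroxy-4,5-dimethoxybenzaldehyde F6 is benzylated (BnBr, K2CO3, DMF) to 3-(benzyloxy)-4,5-dimethoxybenzaldehyde F7. Aldol addition of enolate 10 (from 7, LiN(SiMe3)2, THF, −78 °C) to F7 should give racemic 1-[2,4-bis(benzyloxy)-3,5-dimethoxyphenyl]-3-[3-(benzyloxy)-4,5-dimethoxyphenyl]-3-hydroxypropan-1-one F8. Oxidation with Dess–Martin periodinane then gives 11.

**Further compounds**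

F1 | step 8 | 1-[2,4-bis(benzyloxy)-6-bromo-3,5-dimethoxyphenyl]ethanone | CC(=O)c1c(Br)c(OC)c(OCc2ccccc2)c(OC)c1OCc1ccccc1
F2 | step 8 | 1-[2,4-bis(benzyloxy)-6-bromo-3,5-dimethoxyphenyl]-3-[3-(benzyloxy)-4,5-dimethoxyphenyl]propane-1,3-dione | O=C(CC(=O)c1cc(OC)c(OC)c(OCc2ccccc2)c1)c1c(Br)c(OC)c(OCc2ccccc2)c(OC)c1OCc1ccccc1
F3 | step 2 | 4-(benzyloxy)-2-bromo-3,5-dimethoxybenzaldehyde | O=Cc1cc(OC)c(OCc2ccccc2)c(OC)c1Br
F4 | step 2 | 4-(benzyloxy)-3,5-dimethoxy-2-(4,4,5,5-tetramethyl-1,3,2-dioxaborolan-2-yl)benzaldehyde | O=Cc1cc(OC)c(OCc2ccccc2)c(OC)c1B1OC(C)(C)C(C)(C)O1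
F5 | step 2 | 4-(benzyloxy)-2-hydroxy-3,5-dimethoxybenzaldehyde | O=Cc1cc(OC)c(OCc2ccccc2)c(OC)c1O
F6 | step 7 | 3-hydroxy-4,5-dimethoxybenzaldehyde (purchased) | COc1cc(C=O)cc(O)c1OC
F7 | step 7 | 3-(benzyloxy)-4,5-dimethoxybenzaldehyde | COc1cc(C=O)cc(OCc2ccccc2)c1OC
F8 | step 7 | 1-[2,4-bis(benzyloxy)-3,5-dimethoxyphenyl]-3-[3-(benzyloxy)-4,5-dimethoxyphenyl]-3-hydroxypropan-1-one (racemic) | O=C(CC(O)c1cc(OC)c(OC)c(OCc2ccccc2)c1)c1cc(OC)c(OCc2ccccc2)c(OC)c1OCc1ccccc1
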